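**Retrosynthetic overview**
1. The angelate goes on last. The γ-lactone comes from reduction of a C8 ketone next to a C12 amide, and the C10 methyl from cuprate addition to a C9–C10 enone.
2. Key disconnection C7–C11: an intramolecular oxidative (single-electron) coupling of a C8 ketone enolate with the enolate of a lactamide tethered through the C5 oxygen. It closes the bridging tetrahydrofuran and creates C7 and quaternary C11 in one step.
3. The seven-membered ring comes from ring-closing metathesis of a C1 vinyl group with a C8 vinyl ketone.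
4. Cyclopentane centres: C2 is bought, C1 and quaternary C5 (trans fusion, C5–O already attached) come from conjugate addition and Michael trapping on a 2-alkoxy enone, and C4 from chelation-controlled MeMgBr addition.
5. Ring order: cyclopentane (bought), then cycloheptenone, then tetrahydrofuran (radical step), then γ-lactone.

Notation: locants C1–C15 are those of the guaiane skeleton of the target (C1/C5 ring fusion, C2 ester carbon, C4 carbinol, C7/C8 lactone fusion, C10 methyl-bearing carbon, C11 quaternary ether carbon, C12 carbonyl); α is the face of H-1, β the face of the C5–O bond.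

Assumption: the target is read as the (1R,2S,4R,5R,7S,8R,10R,11S) guaianolide with a (Z)-2-methylbut-2-enoate, and (S)-4-hydroxycyclopent-2-en-1-one, (S)-N,N-dimethyllactamide, N-methoxy-N-methylacrylamide and angelic acid are taken as catalogue compounds.

**Step 1**
Reactants: 1 (S)-4-hydroxycyclopent-2-en-1-one
Product: 2 (S)-4-(tert-butyldimethylsilyloxy)cyclopent-2-en-1-one
Conditions: TBSCl, imidazole, DMF, 0 to 25 °C
Reagents that add atoms: tert-butyldimethylsilyl chloride (CC(C)(C)[Si](C)(C)Cl)
Why: Standard silylation of the secondary alcohol gives the bulky α-silyloxy group that directs step 4, and the C2 centre is not touched.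

**Step 2**
Reactants: 2 (S)-4-(tert-butyldimethylsilyloxy)cyclopent-2-en-1-one
Product: 3 (S)-4-(tert-butyldimethylsilyloxy)-2-iodocyclopent-2-en-1-one
Conditions: I2, pyridine–CH2Cl2, 0 to 25 °C
Reagents that add atoms: iodine (II)
Why: Johnson α-iodination of the enone (pyridine conjugate addition, iodination, elimination) puts a coupling handle on the future C5 without affecting C2.

**Step 3**
Reactants: 3 (S)-4-(tert-butyldimethylsilyloxy)-2-iodocyclopent-2-en-1-one; 4 (S)-N,N-dimethyllactamide
Product: 5 2-alkoxy enone (lactamide O-linked to the α-carbon of the enone)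
Conditions: CuI (10 mol%), 3,4,7,8-tetramethyl-1,10-phenanthroline (20 mol%), Cs2CO3, toluene, 80 °C
Reagents that add atoms: none
Why: Ullmann-type copper-catalysed C–O coupling of the activated vinyl iodide with the secondary alcohol (Buchwald vinyl etherification) installs the future C5–O–C11 ether while C5 is still sp2, and the lactamide centre need not be controlled because it is planarised in step 7.

**Step 4**
Reactants: 5 2-alkoxy enone; 6 N-methoxy-N-methylacrylamide
Product: 8 keto bis-amide (C4 ketone; 2α-OTBS; 1β-vinyl; C5 with β-O-CH(CH3)CONMe2 and α-CH2CH2CON(OMe)Me), via bromomagnesium enolate 7 (not isolated)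
Conditions: CH2=CHMgBr (1.5 equiv), CuBr·SMe2 (10 mol%), THF, −78 °C; then 6 (2 equiv), −78 to −30 °C; NH4Cl(aq)
Reagents that add atoms: vinylmagnesium bromide (C=C[Mg]Br)
Why: In this tandem conjugate addition–Michael reaction (Noyori-type three-component coupling) the vinyl group adds to C1 anti to the α-silyloxy group and the α-alkoxy enolate 7 then attacks the acrylamide anti to the new vinyl group, which sets C1 (β-vinyl) and quaternary C5 (β-oxygen, α-chain) and hence the trans ring fusion.

**Step 5**
Reactants: 8 keto bis-amide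
Product: 10 vinyl ketone carbinol (4α-OH; 4β-CH3; C5 α-CH2CH2COCH=CH2), via bromomagnesium alkoxide 9 (not isolated)
Conditions: MeMgBr (1.2 equiv), CH2Cl2–Et2O, −78 °C; then CH2=CHMgBr (3 equiv), THF, −78 to 0 °C; cold 1 M HCl quench
Reagents that add atoms: methylmagnesium bromide (C[Mg]Br); vinylmagnesium bromide (C=C[Mg]Br)
Why: In the chelation-controlled Grignard addition, magnesium bound to the C4 carbonyl and the C5 ether oxygen turns the C5 side chain over the α face, so methyl enters from the β face (also anti to the α-OTBS) to give the 4α-carbinol, after which the Weinreb ketone synthesis stops cleanly at the vinyl ketone.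

**Step 6**
Reactants: 10 vinyl ketone carbinol
Product: 11 trans-fused hydroazulenone (9-en-8-one; 1α-H; 2α-OTBS; 4α-OH; 5β-O-CH(CH3)CONMe2)
Conditions: second-generation Grubbs catalyst (H2IMes)(PCy3)Cl2Ru=CHPh (5 mol%), CH2Cl2 (0.005 M), 40 °C
Reagents that add atoms: none
Why: Ring-closing metathesis between the C1 vinyl group and the vinyl ketone closes the cycloheptenone with loss of ethene and forms no stereocentre, while the enone it leaves ensures that only C7 can be enolised in step 7.

**Step 7**
Reactants: 11 trans-fused hydroazulenone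
Product: 13 bridged enone amide (C7–C11 bond closed; 5β,11-epoxy; 9-en-8-one), via trilithium trianion 12 (not isolated)
Conditions: LiN(iPr)2 (3.3 equiv), THF, −78 °C; then Fe(acac)3 (2.2 equiv), −78 to 25 °C; NH4Cl(aq)
Reagents that add atoms: none
Why: In this oxidative enolate heterocoupling (Baran type), single-electron oxidation of the α-alkoxy amide enolate gives the captodative C11 radical, which adds to C7 of the ketone dienolate on the β face (the only face the C5–O tether can reach), and the metal-bridged bis-enolate arrangement places the amide over C8 and the methyl outward, setting C7 and quaternary C11.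

**Step 8**
Reactants: 13 bridged enone amide
Product: 14 10α-methyl ketone
Conditions: Me2CuLi (3 equiv, from MeLi and CuI), Et2O, −78 to −20 °C; NH4Cl(aq)
Reagents that add atoms: lithium dimethylcuprate ([Li+].C[Cu-]C)
Why: Gilman conjugate addition takes place on the convex α face of the enone, opposite the oxygen bridge and its inward amide and trans to the C1–C2 bond, and so sets the 10α-methyl group.

**Step 9**
Reactants: 14 10α-methyl ketone
Product: 17 diol lactone (2α,4α-dihydroxy-5β,11-epoxyguaian-12,8β-olide), via hydroxy amide 15 (not isolated), via silyl lactone 16 (not isolated)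
Conditions: NaBH4, MeOH–THF, −40 °C; then 2 M HCl(aq), THF, 45 °C
Reagents that add atoms: none
Why: Hydride attacks the C8 ketone from the open α face (away from the bridge) to give the 8β-alcohol, which lactonises onto the adjacent amide by acid-catalysed N-to-O acyl transfer while the same acid cleaves the silyl ether.

**Step 10**
Reactants: 17 diol lactone; 18 angelic acid
Product: 20 target CNP0293659.1 (2-O-angelate of 17), via mixed anhydride 19 (not isolated)
Conditions: 18, 2,4,6-trichlorobenzoyl chloride, Et3N, toluene, 25 °C; then 17, toluene, 80 °C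
Reagents that add atoms: none
Why: Yamaguchi esterification through mixed anhydride 19 without DMAP acylates only the secondary C2 hydroxyl (the tertiary C4 hydroxyl is inert), keeps the Z geometry of the angelate and leaves C2 with its configuration.

**Compound list**
1 | (S)-4-hydroxycyclopent-2-en-1-one | O[C@@H]1C=CC(=O)C1 | starting material
2 | (S)-4-(tert-butyldimethylsilyloxy)cyclopent-2-en-1-one | CC(C)(C)[Si](C)(C)O[C@@H]1C=CC(=O)C1 | intermediate
3 | (S)-4-(tert-butyldimethylsilyloxy)-2-iodocyclopent-2-en-1-one | CC(C)(C)[Si](C)(C)O[C@@H]1C=C(I)C(=O)C1 | intermediate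
4 | (S)-2-hydroxy-N,N-dimethylpropanamide ((S)-N,N-dimethyllactamide) | C[C@H](O)C(=O)N(C)C | starting material
5 | (S)-2-{[(3S)-3-(tert-butyldimethylsilyloxy)-5-oxocyclopent-1-en-1-yl]oxy}-N,N-dimethylpropanamide | CC(C)(C)[Si](C)(C)O[C@@H]1C=C(O[C@@H](C)C(=O)N(C)C)C(=O)C1 | intermediate
6 | N-methoxy-N-methylprop-2-enamide | C=CC(=O)N(C)OC | starting material
7 | bromomagnesium C4=C5 enolate from 1β-vinyl addition to 5 (vinyl trans to 2α-OTBS) | CC(C)(C)[Si](C)(C)O[C@H]1CC(O[Mg]Br)=C(O[C@@H](C)C(=O)N(C)C)[C@@H]1C=C | intermediate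
8 | cyclopentanone with C4 ketone, 2α-OTBS, 1β-vinyl, and C5 bearing the β-O-CH(CH3)CONMe2 ether and the α-CH2CH2CON(OMe)Me chain | CC(C)(C)[Si](C)(C)O[C@H]1CC(=O)[C@@](O[C@@H](C)C(=O)N(C)C)(CCC(=O)N(C)OC)[C@@H]1C=C | intermediate
9 | bromomagnesium 4α-alkoxide (4β-methyl) of the MeMgBr adduct of 8, Weinreb amide intact | CC(C)(C)[Si](C)(C)O[C@H]1C[C@@](C)(O[Mg]Br)[C@@](O[C@@H](C)C(=O)N(C)C)(CCC(=O)N(C)OC)[C@@H]1C=C | intermediate
10 | cyclopentane with 4α-OH, 4β-CH3, 2α-OTBS, 1β-vinyl, and C5 bearing the β-O-lactamide ether and the α-CH2CH2COCH=CH2 chain | CC(C)(C)[Si](C)(C)O[C@H]1C[C@@](C)(O)[C@@](O[C@@H](C)C(=O)N(C)C)(CCC(=O)C=C)[C@@H]1C=C | intermediate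
11 | trans-fused hydroazulen-8-one with 9,10-alkene, 1α-H, 2α-OTBS, 4α-OH, 4β-CH3, 5β-O-CH(CH3)CONMe2 | CC(C)(C)[Si](C)(C)O[C@H]1C[C@@](C)(O)[C@@]2(O[C@@H](C)C(=O)N(C)C)CCC(=O)C=C[C@H]12 | intermediate
12 | trilithium salt of 11 (C4 alkoxide, C7=C8 dienolate, amide enolate) | CC(C)(C)[Si](C)(C)O[C@H]1C[C@@](C)(O[Li])[C@@]2(OC(C)=C(O[Li])N(C)C)CC=C(O[Li])C=C[C@H]12 | intermediate
13 | 5β,11-epoxy-bridged 9-en-8-one with 7α-H, C11 bearing outward CH3 and inward CONMe2, 2α-OTBS, 4α-OH | CC(C)(C)[Si](C)(C)O[C@H]1C[C@@](C)(O)[C@@]23C[C@H]([C@@](C)(C(=O)N(C)C)O3)C(=O)C=C[C@H]12 | intermediate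
14 | 10α-methyl-8-ketone derived from 13 | CC(C)(C)[Si](C)(C)O[C@H]1C[C@@](C)(O)[C@@]23C[C@H]([C@@](C)(C(=O)N(C)C)O3)C(=O)C[C@@H](C)[C@H]12 | intermediate
15 | 8β-hydroxy amide derived from 14 | CC(C)(C)[Si](C)(C)O[C@H]1C[C@@](C)(O)[C@@]23C[C@H]([C@@](C)(C(=O)N(C)C)O3)[C@H](O)C[C@@H](C)[C@H]12 | intermediate
16 | 2-O-tert-butyldimethylsilyl ether of 17 (cis-fused 12,8β-lactone closed) | CC(C)(C)[Si](C)(C)O[C@H]1C[C@@](C)(O)[C@@]23C[C@H]4[C@@H](C[C@@H](C)[C@H]12)OC(=O)[C@@]4(C)O3 | intermediate
17 | (1R,2S,4R,5R,7S,8R,10R,11S)-2α,4α-dihydroxy-5β,11-epoxyguaian-12,8β-olide | O[C@H]1C[C@@](C)(O)[C@@]23C[C@H]4[C@@H](C[C@@H](C)[C@H]12)OC(=O)[C@@]4(C)O3 | intermediate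
18 | angelic acid ((Z)-2-methylbut-2-enoic acid) | C/C=C(/C)C(=O)O | starting material
19 | angelic 2,4,6-trichlorobenzoic anhydride | C/C=C(/C)C(=O)OC(=O)c1c(Cl)cc(Cl)cc1Cl | intermediate
20 | CNP0293659.1, the 2-O-angelate of 17 | C/C=C(/C)C(=O)O[C@H]1C[C@@](C)(O)[C@@]23C[C@H]4[C@@H](C[C@@H](C)[C@H]12)OC(=O)[C@@]4(C)O3 | target

**Total step count:** 10
**Longest linear sequence:** 10 steps (1 to 20)

**Steps most likely to fail and fallbacks**

Step 3 (copper-catalysed etherification of the base-sensitive iodo enone with a hindered secondary alcohol). The fallback sets out from 2. Nucleophilic epoxidation (H2O2, NaOH, MeOH, −20 °C) anti to the silyloxy group gives the trans-epoxy ketone F1. Its opening at the carbon α to the carbonyl by the sodium alkoxide of 4 (NaH, THF, 0 °C), followed by E1cB loss of the β-hydroxyl, gives the 2-alkoxy enone without passing through an achiral 1,2-dione, and the route is rejoined at 5.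

Step 4 (Michael trapping of a hindered α-alkoxy enolate by the weakly electrophilic acrylamide, with enolate equilibration and loss of the silyloxy group as the competing path). The fallback sets out from 5. The same vinyl addition is followed by trapping with the more reactive methyl acrylate to give the keto ester F2. MeMgBr (−78 °C, then warming) gives the 4α-alkoxide, which closes onto the ester to the cis-fused δ-lactone F3. AlMe3 and MeNH(OMe)·HCl open the lactone to the hydroxy Weinreb amide F4, and CH2=CHMgBr then gives the vinyl ketone, so the route is rejoined at 10.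

Step 7 (the key coupling: trianion formation, the yield of the single-electron coupling and the orientation of the amide at quaternary C11).

**Further compounds**
F1 | step 3 | trans-2,3-epoxy-4-(tert-butyldimethylsilyloxy)cyclopentanone (epoxide anti to the silyloxy group) | CC(C)(C)[Si](C)(C)O[C@@H]1[C@H]2O[C@H]2C(=O)C1
F2 | step 4 | methyl ester analogue of 8 (C5 α-CH2CH2CO2CH3 chain) | CC(C)(C)[Si](C)(C)O[C@H]1CC(=O)[C@@](O[C@@H](C)C(=O)N(C)C)(CCC(=O)OC)[C@@H]1C=C
F3 | step 4 | cis-fused δ-lactone between the 4α-oxygen and the C5 propanoate chain (4β-CH3, 1β-vinyl, 2α-OTBS) | CC(C)(C)[Si](C)(C)O[C@H]1C[C@@]2(C)OC(=O)CC[C@@]2(O[C@@H](C)C(=O)N(C)C)[C@@H]1C=C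
F4 | step 4 | 4α-hydroxy-4β-methyl Weinreb amide (neutral form of 9) | CC(C)(C)[Si](C)(C)O[C@H]1C[C@@](C)(O)[C@@](O[C@@H](C)C(=O)N(C)C)(CCC(=O)N(C)OC)[C@@H]1C=C
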